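Ring A is not coupled to the tetrahydropyran but grown on it. The ring A carbon that lies between two oxygens is the one bonded to C4 of the tetrahydropyran (O1, C2 4-hydroxyphenyl, C3 OH, C5H2, C6 arylethyl), and this is the pattern a cyclobutenone–ynol ether benzannulation delivers. Heating 3-methoxycyclobutenone with a C4 (triisopropylsilyloxy)ethynyl tetrahydropyran joins both alkyne carbons to a vinylketene and closes the benzene ring in one operation, methoxy para to C4. The precursor carries all four stereocentres (2S,3S,4S,6S) and only silyl protecting groups, so the endgame needs fluoride and no acid.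

Key step: step 17

Remark on the chemistry: tetrahydropyran atoms are numbered O1, C2 (aryl), C3 (oxygen), C4 (ring A), C5, C6 (arylethyl); ring A is the phloroglucinol ring and ring B the chalcone aryl ring; TIPS = triisopropylsilyl, TBS = tert-butyldimethylsilyl, MOM = methoxymethyl, ArT = 4-(TIPS-oxy)phenyl. Two design decisions follow from the structure: a C2 benzylic ether of a para-oxygenated aryl group would ionise under acid and epimerise to the all-equatorial isomer, so every hydroxyl is carried as a silyl ether; and a hydride delivered to a C6-substituted oxocarbenium ion would give the 2,6-cis ether, so the C6 side chain is brought in as the carbon nucleophile.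

Step 1
Reactants: 1 4-hydroxybenzaldehyde
Product: 2 4-(TIPS-oxy)benzaldehyde
Conditions: TIPSCl, imidazole, DMF, rt
Reagents that add atoms: chlorotriisopropylsilane, CC(C)[Si](Cl)(C(C)C)C(C)C
Why: Imidazole-promoted silylation of a phenol gives an aryl silyl ether that tolerates the organometallic steps and is removed by fluoride at the end.

Step 2
Reactants: 2 4-(TIPS-oxy)benzaldehyde; 3 3-(methoxymethoxy)prop-1-ene
Product: 5 (1S,2S)-2-(methoxymethoxy)-1-ArT-but-3-en-1-ol, via allylborane 4 (not isolated)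
Conditions: 3, s-BuLi, THF, −78 °C; (+)-Ipc2BOMe; BF3·OEt2; then 2, −78 °C; H2O2, pH 7 buffer, MeOH, 0 °C to rt
Reagents that add atoms: none
Why: Brown alkoxyallylboration, in which the Z-configured γ-alkoxyallylborane 4 reacts through a closed chair transition state to give the syn relationship of the two oxygens, while the isopinocampheyl groups derived from (−)-α-pinene direct the allyl unit to the Re face of the aldehyde, so that the future C2 (S) and C3 (S) centres are set together.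

Step 3
Reactants: 5 (1S,2S)-2-(methoxymethoxy)-1-ArT-but-3-en-1-ol; 6 prop-2-enoyl chloride
Product: 7 (1S,2S)-2-(methoxymethoxy)-1-ArT-but-3-en-1-yl prop-2-enoate
Conditions: i-Pr2NEt, DMAP (catalytic), CH2Cl2, 0 °C
Reagents that add atoms: none
Why: DMAP-catalysed O-acylation of the secondary benzylic alcohol with an acid chloride installs the second alkene for ring closure without touching either stereocentre.

Step 4
Reactants: 7 (1S,2S)-2-(methoxymethoxy)-1-ArT-but-3-en-1-yl prop-2-enoate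
Product: 8 (5S,6S)-5-(methoxymethoxy)-6-ArT-5,6-dihydro-2H-pyran-2-one
Conditions: second-generation Grubbs catalyst (5 mol %), CH2Cl2, 40 °C
Reagents that add atoms: none
Why: Ring-closing metathesis of an acrylate with a terminal alkene is a reliable entry to 5,6-dihydro-2H-pyran-2-ones, driven by loss of ethene, with both stereocentres as spectators.

Step 5
Reactants: 8 (5S,6S)-5-(methoxymethoxy)-6-ArT-5,6-dihydro-2H-pyran-2-one
Product: 9 (5S,6S)-5-hydroxy-6-ArT-5,6-dihydro-2H-pyran-2-one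
Conditions: Me2BBr, CH2Cl2, −78 °C; then THF, aq NaHCO3
Reagents that add atoms: none
Why: Lewis acid-mediated acetal cleavage with bromodimethylborane removes the MOM group at −78 °C while lactone and aryl silyl ether survive, and doing this exchange early means that no acid-labile group ever has to be removed from the finished tetrahydropyran.

Step 6
Reactants: 9 (5S,6S)-5-hydroxy-6-ArT-5,6-dihydro-2H-pyran-2-one
Product: 10 (5S,6S)-5-(TBS-oxy)-6-ArT-5,6-dihydro-2H-pyran-2-one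
Conditions: TBSOTf, 2,6-lutidine, CH2Cl2, −78 to 0 °C
Reagents that add atoms: tert-butyldimethylsilyl trifluoromethanesulfonate, CC(C)(C)[Si](C)(C)OS(=O)(=O)C(F)(F)F
Why: Silylation of a secondary alcohol with a silyl triflate and a hindered pyridine is fast at low temperature, avoids base-induced translactonisation, and installs the bulky group that directs the next step.

Step 7
Reactants: 10 (5S,6S)-5-(TBS-oxy)-6-ArT-5,6-dihydro-2H-pyran-2-one
Product: 12 (4S,5S,6S)-5-(TBS-oxy)-4-ethenyl-6-ArT-oxan-2-one, via silyl ketene acetal 11 (not isolated)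
Conditions: CH2=CHMgBr, CuBr·SMe2 (catalytic), Me3SiCl, THF, −78 °C; aq NH4Cl
Reagents that add atoms: vinylmagnesium bromide, C=C[Mg]Br
Why: Copper-catalysed conjugate addition of a vinyl Grignard reagent accelerated by Me3SiCl, in which the vinyl group adds axially to the half-chair enoate anti to the pseudoaxial C5 silyloxy group and so sets the future C4 centre (S) trans to the C3 oxygen.

Step 8
Reactants: 12 (4S,5S,6S)-5-(TBS-oxy)-4-ethenyl-6-ArT-oxan-2-one
Product: 14 (4S,5S,6S)-5-(TBS-oxy)-4-ethenyl-6-ArT-oxan-2-yl acetate (anomer mixture), via aluminium lactolate 13 (not isolated)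
Conditions: i-Bu2AlH, CH2Cl2, −78 °C; then pyridine, DMAP, Ac2O, −78 to −20 °C
Reagents that add atoms: acetic anhydride, CC(=O)OC(C)=O
Why: Reductive acetylation (hydride reduction of the lactone to its aluminium hemiacetal and O-acetylation in the same flask) gives the anomeric acetate without exposing the ring-opened hydroxy aldehyde, and the anomeric configuration is irrelevant because the centre is ionised in step 11.

Step 9
Reactants: 2 4-(TIPS-oxy)benzaldehyde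
Product: 15 1-(2,2-dibromoethenyl)-4-(TIPS-oxy)benzene
Conditions: CBr4, PPh3, CH2Cl2, 0 °C
Reagents that add atoms: carbon tetrabromide, BrC(Br)(Br)Br
Why: Corey–Fuchs dibromo-olefination of an aromatic aldehyde with the ylide formed from CBr4 and PPh3.

Step 10
Reactants: 15 1-(2,2-dibromoethenyl)-4-(TIPS-oxy)benzene
Product: 17 tributyl[(ArT)ethynyl]stannane, via lithium acetylide 16 (not isolated)
Conditions: n-BuLi (2.1 equiv), THF, −78 °C; then Bu3SnCl, −78 °C to rt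
Reagents that add atoms: tributyltin chloride, CCCC[Sn](Cl)(CCCC)CCCC
Why: The second stage of the Corey–Fuchs sequence (bromine–lithium exchange, 1,2-shift and deprotonation) gives the lithium acetylide, which is stannylated at carbon.

Step 11
Reactants: 14 (4S,5S,6S)-5-(TBS-oxy)-4-ethenyl-6-ArT-oxan-2-yl acetate; 17 tributyl[(ArT)ethynyl]stannane
Product: 18 tert-butyl{[(2S,3S,4S,6R)-4-ethenyl-2-ArT-6-(ArT-ethynyl)oxan-3-yl]oxy}dimethylsilane
Conditions: BF3·OEt2, CH2Cl2, −78 °C; aq NaHCO3 quench at −78 °C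
Reagents that add atoms: none
Why: Lewis acid-mediated C-glycosylation of an anomeric acetate with an alkynylstannane, in which the oxocarbenium ion reacts through the half-chair that has the C3 silyloxy group pseudoaxial (the electrostatically preferred place for an alkoxy group at that position) and the C2 aryl group pseudoequatorial, so that axial attack anti to both places the slim alkyne at C6 trans to the C2 aryl group and cis to the C4 vinyl group (6R, which becomes 6S once the alkyne is saturated).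

Step 12
Reactants: 18 tert-butyl{[(2S,3S,4S,6R)-4-ethenyl-2-ArT-6-(ArT-ethynyl)oxan-3-yl]oxy}dimethylsilane
Product: 19 (2S,3S,4R,6R)-3-(TBS-oxy)-2-ArT-6-(ArT-ethynyl)oxane-4-carbaldehyde
Conditions: OsO4 (catalytic), NaIO4, 2,6-lutidine, dioxane/H2O, rt
Reagents that add atoms: sodium periodate, [Na+].[O-]I(=O)(=O)=O (terminal source of the aldehyde oxygen, relayed by OsO4)
Why: Lemieux–Johnson oxidative cleavage is selective for the terminal alkene over the internal alkyne and the arenes, and the aldehyde formed is equatorial on the ring and therefore already in its stable configuration.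

Step 13
Reactants: 19 (2S,3S,4R,6R)-3-(TBS-oxy)-2-ArT-6-(ArT-ethynyl)oxane-4-carbaldehyde
Product: 20 (2S,3S,4R,6S)-3-(TBS-oxy)-2-ArT-6-(2-ArT-ethyl)oxane-4-carbaldehyde
Conditions: H2 (1 atm), Pd/C, EtOAc, rt
Reagents that add atoms: none
Why: Heterogeneous catalytic hydrogenation saturates the alkyne to the 2-arylethyl chain, while an aliphatic aldehyde, the silyl ethers and the cyclic benzylic ether survive short exposure in an aprotic solvent and no stereocentre is formed.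

Step 14
Reactants: 20 (2S,3S,4R,6S)-3-(TBS-oxy)-2-ArT-6-(2-ArT-ethyl)oxane-4-carbaldehyde
Product: 21 tert-butyl{[(2S,3S,4S,6S)-4-(2,2-dibromoethenyl)-2-ArT-6-(2-ArT-ethyl)oxan-3-yl]oxy}dimethylsilane
Conditions: CBr4, PPh3, Et3N, CH2Cl2, 0 °C
Reagents that add atoms: carbon tetrabromide, BrC(Br)(Br)Br
Why: Buffered Corey–Fuchs dibromo-olefination adds the carbon that becomes the oxygen-bearing alkyne carbon without epimerising the equatorial C4 centre.

Step 15
Reactants: 21 tert-butyl{[(2S,3S,4S,6S)-4-(2,2-dibromoethenyl)-2-ArT-6-(2-ArT-ethyl)oxan-3-yl]oxy}dimethylsilane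
Product: 24 tert-butyldimethyl{[(2S,3S,4S,6S)-2-ArT-6-(2-ArT-ethyl)-4-[(TIPS-oxy)ethynyl]oxan-3-yl]oxy}silane, via lithium acetylide 22 (not isolated), via lithium ynolate 23 (not isolated)
Conditions: n-BuLi (2.1 equiv), THF, −78 °C; LiOOt-Bu (from t-BuOOH and LiN(SiMe3)2), −78 to 0 °C; TIPSOTf, −78 °C
Reagents that add atoms: tert-butyl hydroperoxide, CC(C)(C)OO; triisopropylsilyl trifluoromethanesulfonate, CC(C)[Si](OS(=O)(=O)C(F)(F)F)(C(C)C)C(C)C
Why: The dibromoalkene gives the lithium acetylide (Corey–Fuchs), which is oxidised to the ynolate by oxygen transfer from the lithium peroxide and silylated on oxygen by the bulky silyl triflate, the established acetylide oxidation route to siloxyalkynes, with C4 untouched.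

Step 16
Reactants: 25 cyclobutane-1,3-dione
Product: 26 3-methoxycyclobut-2-en-1-one
Conditions: Me3SiCHN2, MeOH/CH2Cl2, 0 °C
Reagents that add atoms: (trimethylsilyl)diazomethane, C[Si](C)(C)C=[N+]=[N-]
Why: O-methylation of a strongly acidic vinylogous acid (the enol form of the dione) by a diazoalkane gives the vinylogous ester.

Step 17
Reactants: 24 tert-butyldimethyl{[(2S,3S,4S,6S)-2-ArT-6-(2-ArT-ethyl)-4-[(TIPS-oxy)ethynyl]oxan-3-yl]oxy}silane; 26 3-methoxycyclobut-2-en-1-one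
Product: 30 5-methoxy-2-[(2S,3S,4S,6S)-3-(TBS-oxy)-2-ArT-6-(2-ArT-ethyl)oxan-4-yl]-3-(TIPS-oxy)phenol, via vinylketene 27 (not isolated), via vinylcyclobutenone 28 (not isolated), via dienylketene 29 (not isolated)
Conditions: toluene, 80 then 120 °C, sealed tube, 26 in slight excess, no base in work-up
Reagents that add atoms: none
Why: Thermal 4π electrocyclic opening of 26 gives vinylketene 27, which undergoes a regioselective [2+2] cycloaddition with the electron-rich alkyne of 24 (the alkyne carbon on C4 bonds to the ketene carbonyl carbon, the silyloxy-bearing carbon to the ketene α-carbon) to give 28, and a second 4π opening gives dienylketene 29, which closes by 6π electrocyclisation and tautomerises to phenol 30. This is the Danheiser benzannulation of a cyclobutenone with a siloxyalkyne, a known reaction applied here to a new alkyne. Ring A is closed in the 6π-electrocyclic (disrotatory) mode, and the closing bond joins the ketene carbon to the terminal methylene carbon, the same two atoms that were bonded in 26, so the step makes two new C–C bonds between the partners and one ring. No stereocentre is created, and C2, C3, C4 and C6 are spectators under neutral aprotic heating because the C4–H bond is not acidic. The selectivity needed is the regiochemistry of the [2+2] step, fixed by the polarisation of the ynol ether, which puts hydroxyl and silyloxy on the two carbons flanking the C4-bearing carbon and methoxy para to it; chemoselectivity is secured because every hydroxyl is silylated and the siloxyalkyne is the only ketenophile.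

Step 18
Reactants: 30 5-methoxy-2-[(2S,3S,4S,6S)-3-(TBS-oxy)-2-ArT-6-(2-ArT-ethyl)oxan-4-yl]-3-(TIPS-oxy)phenol
Product: 31 {[(2S,3S,4S,6S)-4-[4-methoxy-2,6-bis(TIPS-oxy)phenyl]-2-ArT-6-(2-ArT-ethyl)oxan-3-yl]oxy}(tert-butyl)dimethylsilane
Conditions: TIPSOTf, 2,6-lutidine, CH2Cl2, 0 °C to rt
Reagents that add atoms: triisopropylsilyl trifluoromethanesulfonate, CC(C)[Si](OS(=O)(=O)C(F)(F)F)(C(C)C)C(C)C
Why: Silylation of the remaining ring A phenol with a silyl triflate and a hindered base makes ring A locally symmetric, so that its two open positions become equivalent for the next step.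

Step 19
Reactants: 31 {[(2S,3S,4S,6S)-4-[4-methoxy-2,6-bis(TIPS-oxy)phenyl]-2-ArT-6-(2-ArT-ethyl)oxan-3-yl]oxy}(tert-butyl)dimethylsilane
Product: 32 {[(2S,3S,4S,6S)-4-[3-bromo-4-methoxy-2,6-bis(TIPS-oxy)phenyl]-2-ArT-6-(2-ArT-ethyl)oxan-3-yl]oxy}(tert-butyl)dimethylsilane
Conditions: NBS (1.0 equiv), CH2Cl2, −40 to 0 °C, dark
Reagents that add atoms: N-bromosuccinimide, O=C1CCC(=O)N1Br
Why: Electrophilic aromatic bromination takes place on the tri-oxygenated ring A, far more nucleophilic than the mono-silyloxy arenes, at its single kind of open position (between methoxy and silyloxy), and one equivalent at low temperature limits it to monobromination.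

Step 20
Reactants: 2 4-(TIPS-oxy)benzaldehyde
Product: 33 (2E)-3-ArT-prop-2-enal
Conditions: Ph3P=CHCHO, toluene, 80 °C
Reagents that add atoms: (triphenylphosphoranylidene)acetaldehyde, O=CC=P(c1ccccc1)(c1ccccc1)c1ccccc1
Why: Wittig olefination with a stabilised formyl ylide gives the E-configured cinnamaldehyde.

Step 21
Reactants: 32 {[(2S,3S,4S,6S)-4-[3-bromo-4-methoxy-2,6-bis(TIPS-oxy)phenyl]-2-ArT-6-(2-ArT-ethyl)oxan-3-yl]oxy}(tert-butyl)dimethylsilane; 33 (2E)-3-ArT-prop-2-enal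
Product: 35 (2E)-1-{6-methoxy-3-[(2S,3S,4S,6S)-3-(TBS-oxy)-2-ArT-6-(2-ArT-ethyl)oxan-4-yl]-2,4-bis(TIPS-oxy)phenyl}-3-ArT-prop-2-en-1-ol (carbinol epimers), via aryllithium 34 (not isolated)
Conditions: n-BuLi, THF, −78 °C; then 33, −78 °C; aq NH4Cl
Reagents that add atoms: none
Why: Bromine–lithium exchange gives the ring A aryllithium, which adds 1,2 to the enal at −78 °C before any silyl migration from oxygen to carbon can set in, and the new carbinol centre is removed in the next step so its configuration does not matter.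

Step 22
Reactants: 35 (2E)-1-{6-methoxy-3-[(2S,3S,4S,6S)-3-(TBS-oxy)-2-ArT-6-(2-ArT-ethyl)oxan-4-yl]-2,4-bis(TIPS-oxy)phenyl}-3-ArT-prop-2-en-1-ol
Product: 36 (2E)-1-{6-methoxy-3-[(2S,3S,4S,6S)-3-(TBS-oxy)-2-ArT-6-(2-ArT-ethyl)oxan-4-yl]-2,4-bis(TIPS-oxy)phenyl}-3-ArT-prop-2-en-1-one
Conditions: MnO2, CH2Cl2, rt
Reagents that add atoms: none
Why: MnO2 oxidation of a doubly activated (benzylic and allylic) alcohol gives the chalcone without isomerising the E alkene.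

Step 23
Reactants: 36 (2E)-1-{6-methoxy-3-[(2S,3S,4S,6S)-3-(TBS-oxy)-2-ArT-6-(2-ArT-ethyl)oxan-4-yl]-2,4-bis(TIPS-oxy)phenyl}-3-ArT-prop-2-en-1-one
Product: 37 (2E)-1-{2,4-dihydroxy-3-[(2S,3S,4S,6S)-3-hydroxy-2-(4-hydroxyphenyl)-6-[2-(4-hydroxyphenyl)ethyl]oxan-4-yl]-6-methoxyphenyl}-3-(4-hydroxyphenyl)prop-2-en-1-one (CNP0310862.1)
Conditions: n-Bu4NF, AcOH, THF, 0 to 40 °C
Reagents that add atoms: none
Why: Fluoride-mediated cleavage of all six silyl ethers under acetic acid buffering releases the five phenols and the C3 alcohol without acid, so the C2 benzylic ether should not epimerise and the ortho-hydroxychalcone should not cyclise.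

Compound list
1 | 4-hydroxybenzaldehyde | O=Cc1ccc(O)cc1 | starting material
2 | 4-(TIPS-oxy)benzaldehyde | O=Cc1ccc(O[Si](C(C)C)(C(C)C)C(C)C)cc1 | intermediate
3 | 3-(methoxymethoxy)prop-1-ene (allyl MOM ether) | C=CCOCOC | starting material
4 | [(2Z)-3-(methoxymethoxy)prop-2-en-1-yl]bis(isopinocampheyl)borane, isopinocampheyl groups from (−)-α-pinene | COCO/C=C\CB([C@H]1C[C@H]2C[C@@H]([C@@H]1C)C2(C)C)[C@H]1C[C@H]2C[C@@H]([C@@H]1C)C2(C)C | intermediate (not isolated)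
5 | (1S,2S)-2-(methoxymethoxy)-1-ArT-but-3-en-1-ol | O[C@@H](c1ccc(O[Si](C(C)C)(C(C)C)C(C)C)cc1)[C@H](C=C)OCOC | intermediate
6 | prop-2-enoyl chloride (acryloyl chloride) | C=CC(=O)Cl | starting material
7 | (1S,2S)-2-(methoxymethoxy)-1-ArT-but-3-en-1-yl prop-2-enoate | C=CC(=O)O[C@@H](c1ccc(O[Si](C(C)C)(C(C)C)C(C)C)cc1)[C@H](C=C)OCOC | intermediate
8 | (5S,6S)-5-(methoxymethoxy)-6-ArT-5,6-dihydro-2H-pyran-2-one | O1[C@@H](c2ccc(O[Si](C(C)C)(C(C)C)C(C)C)cc2)[C@@H](OCOC)C=CC1=O | intermediate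
9 | (5S,6S)-5-hydroxy-6-ArT-5,6-dihydro-2H-pyran-2-one | O1[C@@H](c2ccc(O[Si](C(C)C)(C(C)C)C(C)C)cc2)[C@@H](O)C=CC1=O | intermediate
10 | (5S,6S)-5-(TBS-oxy)-6-ArT-5,6-dihydro-2H-pyran-2-one | O1[C@@H](c2ccc(O[Si](C(C)C)(C(C)C)C(C)C)cc2)[C@@H](O[Si](C)(C)C(C)(C)C)C=CC1=O | intermediate
11 | trimethylsilyl ketene acetal of lactone 12 (6-(trimethylsilyloxy)-3,4-dihydro-2H-pyran carrying the 2-ArT, 3-TBS-oxy and 4-ethenyl groups of 12) | O1[C@@H](c2ccc(O[Si](C(C)C)(C(C)C)C(C)C)cc2)[C@@H](O[Si](C)(C)C(C)(C)C)[C@H](C=C)C=C1O[Si](C)(C)C | intermediate (not isolated)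
12 | (4S,5S,6S)-5-(TBS-oxy)-4-ethenyl-6-ArT-oxan-2-one | O1[C@@H](c2ccc(O[Si](C(C)C)(C(C)C)C(C)C)cc2)[C@@H](O[Si](C)(C)C(C)(C)C)[C@H](C=C)CC1=O | intermediate
13 | diisobutylaluminium hemiacetal (lactolate) of 12 | O1[C@@H](c2ccc(O[Si](C(C)C)(C(C)C)C(C)C)cc2)[C@@H](O[Si](C)(C)C(C)(C)C)[C@H](C=C)CC1O[Al](CC(C)C)CC(C)C | intermediate (not isolated)
14 | (4S,5S,6S)-5-(TBS-oxy)-4-ethenyl-6-ArT-oxan-2-yl acetate, anomer mixture | O1[C@@H](c2ccc(O[Si](C(C)C)(C(C)C)C(C)C)cc2)[C@@H](O[Si](C)(C)C(C)(C)C)[C@H](C=C)CC1OC(C)=O | intermediate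
15 | 1-(2,2-dibromoethenyl)-4-(TIPS-oxy)benzene | BrC(Br)=Cc1ccc(O[Si](C(C)C)(C(C)C)C(C)C)cc1 | intermediate
16 | [(ArT)ethynyl]lithium | [Li]C#Cc1ccc(O[Si](C(C)C)(C(C)C)C(C)C)cc1 | intermediate (not isolated)
17 | tributyl[(ArT)ethynyl]stannane | CCCC[Sn](CCCC)(CCCC)C#Cc1ccc(O[Si](C(C)C)(C(C)C)C(C)C)cc1 | intermediate
18 | tert-butyl{[(2S,3S,4S,6R)-4-ethenyl-2-ArT-6-(ArT-ethynyl)oxan-3-yl]oxy}dimethylsilane | C=C[C@@H]1C[C@H](C#Cc2ccc(O[Si](C(C)C)(C(C)C)C(C)C)cc2)O[C@@H](c2ccc(O[Si](C(C)C)(C(C)C)C(C)C)cc2)[C@H]1O[Si](C)(C)C(C)(C)C | intermediate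
19 | (2S,3S,4R,6R)-3-(TBS-oxy)-2-ArT-6-(ArT-ethynyl)oxane-4-carbaldehyde | O=C[C@@H]1C[C@H](C#Cc2ccc(O[Si](C(C)C)(C(C)C)C(C)C)cc2)O[C@@H](c2ccc(O[Si](C(C)C)(C(C)C)C(C)C)cc2)[C@H]1O[Si](C)(C)C(C)(C)C | intermediate
20 | (2S,3S,4R,6S)-3-(TBS-oxy)-2-ArT-6-(2-ArT-ethyl)oxane-4-carbaldehyde | O=C[C@@H]1C[C@H](CCc2ccc(O[Si](C(C)C)(C(C)C)C(C)C)cc2)O[C@@H](c2ccc(O[Si](C(C)C)(C(C)C)C(C)C)cc2)[C@H]1O[Si](C)(C)C(C)(C)C | intermediate
21 | tert-butyl{[(2S,3S,4S,6S)-4-(2,2-dibromoethenyl)-2-ArT-6-(2-ArT-ethyl)oxan-3-yl]oxy}dimethylsilane | BrC(Br)=C[C@@H]1C[C@H](CCc2ccc(O[Si](C(C)C)(C(C)C)C(C)C)cc2)O[C@@H](c2ccc(O[Si](C(C)C)(C(C)C)C(C)C)cc2)[C@H]1O[Si](C)(C)C(C)(C)C | intermediate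
22 | C4 lithium acetylide of the tetrahydropyran (ethynyllithium on C4 of the ring of 21) | [Li]C#C[C@@H]1C[C@H](CCc2ccc(O[Si](C(C)C)(C(C)C)C(C)C)cc2)O[C@@H](c2ccc(O[Si](C(C)C)(C(C)C)C(C)C)cc2)[C@H]1O[Si](C)(C)C(C)(C)C | intermediate (not isolated)
23 | C4 lithium ynolate of the tetrahydropyran (lithium alkynolate on C4) | [Li]OC#C[C@@H]1C[C@H](CCc2ccc(O[Si](C(C)C)(C(C)C)C(C)C)cc2)O[C@@H](c2ccc(O[Si](C(C)C)(C(C)C)C(C)C)cc2)[C@H]1O[Si](C)(C)C(C)(C)C | intermediate (not isolated)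
24 | tert-butyldimethyl{[(2S,3S,4S,6S)-2-ArT-6-(2-ArT-ethyl)-4-[(TIPS-oxy)ethynyl]oxan-3-yl]oxy}silane (C4 siloxyalkyne) | CC(C)[Si](C(C)C)(C(C)C)OC#C[C@@H]1C[C@H](CCc2ccc(O[Si](C(C)C)(C(C)C)C(C)C)cc2)O[C@@H](c2ccc(O[Si](C(C)C)(C(C)C)C(C)C)cc2)[C@H]1O[Si](C)(C)C(C)(C)C | intermediate
25 | cyclobutane-1,3-dione | O=C1CC(=O)C1 | starting material
26 | 3-methoxycyclobut-2-en-1-one | COC1=CC(=O)C1 | intermediate
27 | 3-methoxybuta-1,3-dien-1-one (vinylketene) | COC(=C)C=C=O | intermediate (not isolated)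
28 | 4-(1-methoxyethenyl)-2-[(2S,3S,4S,6S)-3-(TBS-oxy)-2-ArT-6-(2-ArT-ethyl)oxan-4-yl]-3-(TIPS-oxy)cyclobut-2-en-1-one | COC(=C)C1C(O[Si](C(C)C)(C(C)C)C(C)C)=C([C@@H]2C[C@H](CCc3ccc(O[Si](C(C)C)(C(C)C)C(C)C)cc3)O[C@@H](c3ccc(O[Si](C(C)C)(C(C)C)C(C)C)cc3)[C@H]2O[Si](C)(C)C(C)(C)C)C1=O | intermediate (not isolated)
29 | 5-methoxy-2-[(2S,3S,4S,6S)-3-(TBS-oxy)-2-ArT-6-(2-ArT-ethyl)oxan-4-yl]-3-(TIPS-oxy)hexa-1,3,5-trien-1-one (dienylketene) | C=C(OC)C=C(O[Si](C(C)C)(C(C)C)C(C)C)C(=C=O)[C@@H]1C[C@H](CCc2ccc(O[Si](C(C)C)(C(C)C)C(C)C)cc2)O[C@@H](c2ccc(O[Si](C(C)C)(C(C)C)C(C)C)cc2)[C@H]1O[Si](C)(C)C(C)(C)C | intermediate (not isolated)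
30 | 5-methoxy-2-[(2S,3S,4S,6S)-3-(TBS-oxy)-2-ArT-6-(2-ArT-ethyl)oxan-4-yl]-3-(TIPS-oxy)phenol | COc1cc(O)c([C@@H]2C[C@H](CCc3ccc(O[Si](C(C)C)(C(C)C)C(C)C)cc3)O[C@@H](c3ccc(O[Si](C(C)C)(C(C)C)C(C)C)cc3)[C@H]2O[Si](C)(C)C(C)(C)C)c(O[Si](C(C)C)(C(C)C)C(C)C)c1 | intermediate
31 | {[(2S,3S,4S,6S)-4-[4-methoxy-2,6-bis(TIPS-oxy)phenyl]-2-ArT-6-(2-ArT-ethyl)oxan-3-yl]oxy}(tert-butyl)dimethylsilane | COc1cc(O[Si](C(C)C)(C(C)C)C(C)C)c([C@@H]2C[C@H](CCc3ccc(O[Si](C(C)C)(C(C)C)C(C)C)cc3)O[C@@H](c3ccc(O[Si](C(C)C)(C(C)C)C(C)C)cc3)[C@H]2O[Si](C)(C)C(C)(C)C)c(O[Si](C(C)C)(C(C)C)C(C)C)c1 | intermediate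
32 | {[(2S,3S,4S,6S)-4-[3-bromo-4-methoxy-2,6-bis(TIPS-oxy)phenyl]-2-ArT-6-(2-ArT-ethyl)oxan-3-yl]oxy}(tert-butyl)dimethylsilane | COc1cc(O[Si](C(C)C)(C(C)C)C(C)C)c([C@@H]2C[C@H](CCc3ccc(O[Si](C(C)C)(C(C)C)C(C)C)cc3)O[C@@H](c3ccc(O[Si](C(C)C)(C(C)C)C(C)C)cc3)[C@H]2O[Si](C)(C)C(C)(C)C)c(O[Si](C(C)C)(C(C)C)C(C)C)c1Br | intermediate
33 | (2E)-3-ArT-prop-2-enal | O=C/C=C/c1ccc(O[Si](C(C)C)(C(C)C)C(C)C)cc1 | intermediate
34 | ring A aryllithium (lithium in place of bromine in 32) | COc1cc(O[Si](C(C)C)(C(C)C)C(C)C)c([C@@H]2C[C@H](CCc3ccc(O[Si](C(C)C)(C(C)C)C(C)C)cc3)O[C@@H](c3ccc(O[Si](C(C)C)(C(C)C)C(C)C)cc3)[C@H]2O[Si](C)(C)C(C)(C)C)c(O[Si](C(C)C)(C(C)C)C(C)C)c1[Li] | intermediate (not isolated)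
35 | (2E)-1-{6-methoxy-3-[(2S,3S,4S,6S)-3-(TBS-oxy)-2-ArT-6-(2-ArT-ethyl)oxan-4-yl]-2,4-bis(TIPS-oxy)phenyl}-3-ArT-prop-2-en-1-ol, carbinol epimers | COc1cc(O[Si](C(C)C)(C(C)C)C(C)C)c([C@@H]2C[C@H](CCc3ccc(O[Si](C(C)C)(C(C)C)C(C)C)cc3)O[C@@H](c3ccc(O[Si](C(C)C)(C(C)C)C(C)C)cc3)[C@H]2O[Si](C)(C)C(C)(C)C)c(O[Si](C(C)C)(C(C)C)C(C)C)c1C(O)/C=C/c1ccc(O[Si](C(C)C)(C(C)C)C(C)C)cc1 | intermediate
36 | (2E)-1-{6-methoxy-3-[(2S,3S,4S,6S)-3-(TBS-oxy)-2-ArT-6-(2-ArT-ethyl)oxan-4-yl]-2,4-bis(TIPS-oxy)phenyl}-3-ArT-prop-2-en-1-one | COc1cc(O[Si](C(C)C)(C(C)C)C(C)C)c([C@@H]2C[C@H](CCc3ccc(O[Si](C(C)C)(C(C)C)C(C)C)cc3)O[C@@H](c3ccc(O[Si](C(C)C)(C(C)C)C(C)C)cc3)[C@H]2O[Si](C)(C)C(C)(C)C)c(O[Si](C(C)C)(C(C)C)C(C)C)c1C(=O)/C=C/c1ccc(O[Si](C(C)C)(C(C)C)C(C)C)cc1 | intermediate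
37 | (2E)-1-{2,4-dihydroxy-3-[(2S,3S,4S,6S)-3-hydroxy-2-(4-hydroxyphenyl)-6-[2-(4-hydroxyphenyl)ethyl]oxan-4-yl]-6-methoxyphenyl}-3-(4-hydroxyphenyl)prop-2-en-1-one | COc1cc(O)c([C@@H]2C[C@H](CCc3ccc(O)cc3)O[C@@H](c3ccc(O)cc3)[C@H]2O)c(O)c1C(=O)/C=C/c1ccc(O)cc1 | target

Total step count: 23. Longest linear sequence: 19 steps from 4-hydroxybenzaldehyde (steps 1–8, 11–15, 17–19, 21–23); steps 9, 10, 16 and 20 are convergent branches.

Steps most likely to fail, in order of risk: 17, 11, 15.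

Step 17. The 4π opening of the donor-stabilised cyclobutenone 26 may be so sluggish that siloxyalkyne 24 decomposes or the ketene oligomerises at the temperature required. In that case the same vinylketene 27 would be generated at room temperature by photochemical Wolff rearrangement. Commercial 3,3-dimethoxybutan-2-one would lose methanol (TsOH, heat) to give 3-methoxybut-3-en-2-one F1. Trifluoroacetylation (LiN(SiMe3)2, CF3CO2CH2CF3, THF, −78 °C) would give 1,1,1-trifluoro-5-methoxyhex-5-ene-2,4-dione F2, and deacylative diazo transfer (MsN3, Et3N, MeCN) would give 1-diazo-3-methoxybut-3-en-2-one F3. Irradiating F3 together with 24 (hν, CH2Cl2, rt), followed by brief warming to complete ring opening and 6π closure, should give phenol 30. This fallback sets out from 24 and returns to the route at 30.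

Step 11. Axial attack on the C6 oxocarbenium ion may show poor facial selectivity, because the C4 vinyl group sits syn to the incoming nucleophile in the preferred half-chair. C6 would then be set by reagent control followed by substitution with inversion. Lactone 12 and lithium acetylide 16 (BF3·OEt2, THF, −78 °C) would give (5S,6S,7S)-6-(TBS-oxy)-5-ethenyl-7-hydroxy-1,7-bis(ArT)hept-1-yn-3-one F4. Noyori transfer hydrogenation with RuCl[(S,S)-TsDPEN](p-cymene) and HCO2H/Et3N would give (1S,2S,3S,5S)-2-(TBS-oxy)-3-ethenyl-1,7-bis(ArT)hept-6-yne-1,5-diol F5. Mesylation of the less hindered propargylic hydroxyl (MsCl, Et3N, CH2Cl2, −40 °C) would give (3S,5S,6S,7S)-6-(TBS-oxy)-5-ethenyl-7-hydroxy-1,7-bis(ArT)hept-1-yn-3-yl methanesulfonate F6. KN(SiMe3)2 in THF at 0 °C would then close the ring by intramolecular SN2 displacement with inversion. This fallback sets out from 12 and returns to the route at 18.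

Step 15. Oxygen transfer to the acetylide may be incomplete, or the ynolate may silylate on carbon to a silylketene. The ynolate would then be reached by ester homologation. Aldehyde 20 would be oxidised (NaClO2, NaH2PO4, 2-methylbut-2-ene, t-BuOH/H2O) to (2S,3S,4R,6S)-3-(TBS-oxy)-2-ArT-6-(2-ArT-ethyl)oxane-4-carboxylic acid F7 and methylated (Me3SiCHN2, MeOH) to methyl (2S,3S,4R,6S)-3-(TBS-oxy)-2-ArT-6-(2-ArT-ethyl)oxane-4-carboxylate F8. LiCHBr2 (CH2Br2 and lithium 2,2,6,6-tetramethylpiperidide, LiNC9H18, THF, −78 °C) would add to give 2,2-dibromo-1-[(2S,3S,4R,6S)-3-(TBS-oxy)-2-ArT-6-(2-ArT-ethyl)oxan-4-yl]ethan-1-one F9 as its enolate. n-BuLi would trigger the Kowalski rearrangement, C4 migrating with retention, to lithium ynolate 23, which is silylated with TIPSOTf as before. This fallback sets out from 20 and returns to the route at 24.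

Further compounds
F1 | step 17 | 3-methoxybut-3-en-2-one | COC(=C)C(C)=O
F2 | step 17 | 1,1,1-trifluoro-5-methoxyhex-5-ene-2,4-dione | COC(=C)C(=O)CC(=O)C(F)(F)F
F3 | step 17 | 1-diazo-3-methoxybut-3-en-2-one | COC(=C)C(=O)C=[N+]=[N-]
F4 | step 11 | (5S,6S,7S)-6-(TBS-oxy)-5-ethenyl-7-hydroxy-1,7-bis(ArT)hept-1-yn-3-one | O[C@@H](c1ccc(O[Si](C(C)C)(C(C)C)C(C)C)cc1)[C@@H](O[Si](C)(C)C(C)(C)C)[C@H](C=C)CC(=O)C#Cc1ccc(O[Si](C(C)C)(C(C)C)C(C)C)cc1
F5 | step 11 | (1S,2S,3S,5S)-2-(TBS-oxy)-3-ethenyl-1,7-bis(ArT)hept-6-yne-1,5-diol | O[C@@H](c1ccc(O[Si](C(C)C)(C(C)C)C(C)C)cc1)[C@@H](O[Si](C)(C)C(C)(C)C)[C@H](C=C)C[C@H](O)C#Cc1ccc(O[Si](C(C)C)(C(C)C)C(C)C)cc1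
F6 | step 11 | (3S,5S,6S,7S)-6-(TBS-oxy)-5-ethenyl-7-hydroxy-1,7-bis(ArT)hept-1-yn-3-yl methanesulfonate | O[C@@H](c1ccc(O[Si](C(C)C)(C(C)C)C(C)C)cc1)[C@@H](O[Si](C)(C)C(C)(C)C)[C@H](C=C)C[C@H](OS(C)(=O)=O)C#Cc1ccc(O[Si](C(C)C)(C(C)C)C(C)C)cc1
F7 | step 15 | (2S,3S,4R,6S)-3-(TBS-oxy)-2-ArT-6-(2-ArT-ethyl)oxane-4-carboxylic acid | OC(=O)[C@@H]1C[C@H](CCc2ccc(O[Si](C(C)C)(C(C)C)C(C)C)cc2)O[C@@H](c2ccc(O[Si](C(C)C)(C(C)C)C(C)C)cc2)[C@H]1O[Si](C)(C)C(C)(C)C
F8 | step 15 | methyl (2S,3S,4R,6S)-3-(TBS-oxy)-2-ArT-6-(2-ArT-ethyl)oxane-4-carboxylate | COC(=O)[C@@H]1C[C@H](CCc2ccc(O[Si](C(C)C)(C(C)C)C(C)C)cc2)O[C@@H](c2ccc(O[Si](C(C)C)(C(C)C)C(C)C)cc2)[C@H]1O[Si](C)(C)C(C)(C)C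
F9 | step 15 | 2,2-dibromo-1-[(2S,3S,4R,6S)-3-(TBS-oxy)-2-ArT-6-(2-ArT-ethyl)oxan-4-yl]ethan-1-one | BrC(Br)C(=O)[C@@H]1C[C@H](CCc2ccc(O[Si](C(C)C)(C(C)C)C(C)C)cc2)O[C@@H](c2ccc(O[Si](C(C)C)(C(C)C)C(C)C)cc2)[C@H]1O[Si](C)(C)C(C)(C)C
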